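**Plan**
1. Rings: A = methyl ester ring, B = central 2-methoxy ring, C = terminal 2,4-dihydroxy ring. Retrosynthetic cuts, in order: the two O-benzyl groups on ring C; the C1(ring C)–C(=O) bond of the C→B ester, giving a ring C aryl iodide, CO and the ring B 4-phenol of the A–B didepside; the ring B acyl–O4(ring A) ester bond.
2. Enabling feature: this ester carbonyl is one carbon at the oxidation level of CO. It sits between C1 of ring C (flanked by C2–O and C6–CH3, so poor for acyl substitution but suited to CO insertion into an aryl–Pd bond) and O4 of ring B, the only phenol of the A–B didepside not chelated to an ortho ester carbonyl.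
3. Forward: methyl orsellinate is used twice (ring A as bought; ring B after 4-O-benzylation, 2-O-methylation and saponification). Esterification joins A and B, hydrogenolysis frees ring B 4-OH, ring C comes from orcinol by dibenzylation and iodination, the three-component Pd carbonylation joins the chain, and a final hydrogenolysis gives the target.
4. No ring is built (all three benzene rings are bought) and no stereochemistry has to be set.

Key step: step 8

Assumption: the target has no stereocentre and no configurationally stable axis (the aryl esters rotate freely), so it is one achiral compound and no stereocontrol is needed.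

**Route**

Step 1
Reactants: 1 methyl 2,4-dihydroxy-6-methylbenzoate (methyl orsellinate)
Product: 2 methyl 4-(benzyloxy)-2-hydroxy-6-methylbenzoate
Conditions: BnBr (1.05 equiv), K2CO3, acetone, reflux
Reagents that add atoms: benzyl bromide, BrCc1ccccc1
Why: Williamson etherification, in which the 4-OH is the more acidic and accessible phenol while the 2-OH is held in a hydrogen bond to the ester carbonyl, so mono-benzylation at O4 is expected.

Step 2
Reactants: 2 methyl 4-(benzyloxy)-2-hydroxy-6-methylbenzoate
Product: 3 methyl 4-(benzyloxy)-2-methoxy-6-methylbenzoate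
Conditions: MeI, K2CO3, DMF, 50 °C
Reagents that add atoms: iodomethane, CI
Why: Williamson O-methylation of the remaining chelated 2-OH, which needs the polar solvent and warming but has no competing site.

Step 3
Reactants: 3 methyl 4-(benzyloxy)-2-methoxy-6-methylbenzoate
Product: 4 4-(benzyloxy)-2-methoxy-6-methylbenzoic acid
Conditions: KOH, DMSO–H2O (4:1), 90 °C; then aq. HCl
Reagents that add atoms: potassium hydroxide, [K+].[OH-]
Why: Saponification (BAc2) of a di-ortho-substituted methyl benzoate, for which poorly solvated hydroxide in aqueous DMSO is the usual remedy, the benzyl and methyl ethers being inert to base.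

Step 4
Reactants: 4 4-(benzyloxy)-2-methoxy-6-methylbenzoic acid; 1 methyl 2,4-dihydroxy-6-methylbenzoate
Product: 6 methyl 4-{[4-(benzyloxy)-2-methoxy-6-methylbenzoyl]oxy}-2-hydroxy-6-methylbenzoate, via mixed trifluoroacetic anhydride 5 (not isolated)
Conditions: TFAA (2 equiv), toluene, 0 °C → rt
Reagents that add atoms: trifluoroacetic anhydride, O=C(OC(=O)C(F)(F)F)C(F)(F)F (its atoms are carried only by intermediate 5, none by 6)
Why: Mixed-anhydride (TFAA) depside esterification, in which the electron-rich acid forms acyl trifluoroacetate 5 that acylates the free 4-OH of 1 while the 2-OH, hydrogen-bonded to and flanked by the ester, stays unreacted.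

Step 5
Reactants: 6 methyl 4-{[4-(benzyloxy)-2-methoxy-6-methylbenzoyl]oxy}-2-hydroxy-6-methylbenzoate
Product: 7 methyl 2-hydroxy-4-[(4-hydroxy-2-methoxy-6-methylbenzoyl)oxy]-6-methylbenzoate
Conditions: H2 (1 atm), 10% Pd/C, EtOAc, rt
Reagents that add atoms: none
Why: Catalytic hydrogenolysis of the benzyl aryl ether over Pd/C in a non-nucleophilic solvent should leave the aryl ester and the methyl ester untouched.

Step 6
Reactants: 8 orcinol (5-methylbenzene-1,3-diol)
Product: 9 1,3-bis(benzyloxy)-5-methylbenzene
Conditions: BnBr (2.2 equiv), K2CO3, DMF, 60 °C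
Reagents that add atoms: benzyl bromide, BrCc1ccccc1
Why: Double Williamson etherification of the two equivalent phenols of orcinol.

Step 7
Reactants: 9 1,3-bis(benzyloxy)-5-methylbenzene
Product: 10 1,5-bis(benzyloxy)-2-iodo-3-methylbenzene
Conditions: NIS (1.0 equiv), MeCN, 0 °C → rt, dark
Reagents that add atoms: N-iodosuccinimide, O=C1CCC(=O)N1I
Why: Electrophilic aromatic iodination (SEAr) of a 3,5-dialkoxytoluene should take place at C2, ortho to the methyl group and para to one benzyloxy group, and not at the more crowded C4 between the two benzyloxy groups, with one equivalent of NIS limiting di-iodination.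

Step 8
Reactants: 10 1,5-bis(benzyloxy)-2-iodo-3-methylbenzene; 7 methyl 2-hydroxy-4-[(4-hydroxy-2-methoxy-6-methylbenzoyl)oxy]-6-methylbenzoate
Product: 12 methyl 4-[(4-{[2,4-bis(benzyloxy)-6-methylbenzoyl]oxy}-2-methoxy-6-methylbenzoyl)oxy]-2-hydroxy-6-methylbenzoate, via aroylpalladium(II) iodide 11 (not isolated)
Conditions: CO (1 atm), Pd(OAc)2 (5 mol %), Xantphos (7.5 mol %), Et3N (3 equiv), toluene, 90 °C
Reagents that add atoms: carbon monoxide, [C-]#[O+]
Why: Pd(0)/Xantphos adds oxidatively to the C–I bond of 10, CO coordinates and inserts into the aryl–Pd bond to forge the bond between C1 of ring C and the new carbonyl carbon (aroylpalladium 11), and the triethylammonium phenoxide of 7 then attacks at Pd/acyl so that reductive elimination closes the O–C(=O) bond and returns Pd(0). The closest known reaction type is the Heck-type palladium-catalysed aryloxycarbonylation of aryl iodides with phenols under CO, run here as a three-component union of 10, CO and 7. No ring is closed and no stereocentre is formed, so neither a mode of closure nor a stereocontrol element applies. The step needs site selectivity between the two phenols of 7, which is secured because ring B 4-OH is unhindered and acidified by its para ester whereas ring A 2-OH is tied up in a six-membered hydrogen bond to the methyl ester carbonyl and shielded by it. It also needs CO insertion to outrun direct C–O coupling, hydrodeiodination and C–H arylation of the ortho benzyl ether, which the CO atmosphere, the wide-bite-angle ligand, the mild amine base and the relief of di-ortho strain on going from aryl- to aroylpalladium should ensure. The benzyl ethers on ring C keep its own oxygens from competing as nucleophiles, and the di-ortho-substituted esters already present should resist phenoxide transesterification at this temperature.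

Step 9
Reactants: 12 methyl 4-[(4-{[2,4-bis(benzyloxy)-6-methylbenzoyl]oxy}-2-methoxy-6-methylbenzoyl)oxy]-2-hydroxy-6-methylbenzoate
Product: 13 methyl 4-[(4-{[2,4-dihydroxy-6-methylbenzoyl]oxy}-2-methoxy-6-methylbenzoyl)oxy]-2-hydroxy-6-methylbenzoate
Conditions: H2 (1 atm), 10% Pd/C, EtOAc–THF, rt
Reagents that add atoms: none
Why: Catalytic hydrogenolysis should remove both benzyl ethers of ring C in one operation without touching the three ester groups, as is standard for depsides.

**Compound list**
1 | methyl 2,4-dihydroxy-6-methylbenzoate (methyl orsellinate) | COC(=O)c1c(C)cc(O)cc1O | starting material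
2 | methyl 4-(benzyloxy)-2-hydroxy-6-methylbenzoate | COC(=O)c1c(C)cc(OCc2ccccc2)cc1O | intermediate
3 | methyl 4-(benzyloxy)-2-methoxy-6-methylbenzoate | COC(=O)c1c(C)cc(OCc2ccccc2)cc1OC | intermediate
4 | 4-(benzyloxy)-2-methoxy-6-methylbenzoic acid | OC(=O)c1c(C)cc(OCc2ccccc2)cc1OC | intermediate
5 | 4-(benzyloxy)-2-methoxy-6-methylbenzoic trifluoroacetic anhydride | O=C(OC(=O)C(F)(F)F)c1c(C)cc(OCc2ccccc2)cc1OC | intermediate (not isolated)
6 | methyl 4-{[4-(benzyloxy)-2-methoxy-6-methylbenzoyl]oxy}-2-hydroxy-6-methylbenzoate | COC(=O)c1c(C)cc(OC(=O)c2c(C)cc(OCc3ccccc3)cc2OC)cc1O | intermediate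
7 | methyl 2-hydroxy-4-[(4-hydroxy-2-methoxy-6-methylbenzoyl)oxy]-6-methylbenzoate | COC(=O)c1c(C)cc(OC(=O)c2c(C)cc(O)cc2OC)cc1O | intermediate
8 | orcinol (5-methylbenzene-1,3-diol) | Cc1cc(O)cc(O)c1 | starting material
9 | 1,3-bis(benzyloxy)-5-methylbenzene | Cc1cc(OCc2ccccc2)cc(OCc2ccccc2)c1 | intermediate
10 | 1,5-bis(benzyloxy)-2-iodo-3-methylbenzene | Cc1cc(OCc2ccccc2)cc(OCc2ccccc2)c1I | intermediate
11 | [2,4-bis(benzyloxy)-6-methylbenzoyl]palladium(II) iodide (Xantphos on Pd not drawn) | O=C([Pd]I)c1c(C)cc(OCc2ccccc2)cc1OCc1ccccc1 | intermediate (not isolated)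
12 | methyl 4-[(4-{[2,4-bis(benzyloxy)-6-methylbenzoyl]oxy}-2-methoxy-6-methylbenzoyl)oxy]-2-hydroxy-6-methylbenzoate | COC(=O)c1c(C)cc(OC(=O)c2c(C)cc(OC(=O)c3c(C)cc(OCc4ccccc4)cc3OCc3ccccc3)cc2OC)cc1O | intermediate
13 | methyl 4-[(4-{[2,4-dihydroxy-6-methylbenzoyl]oxy}-2-methoxy-6-methylbenzoyl)oxy]-2-hydroxy-6-methylbenzoate | COC(=O)c1c(C)cc(OC(=O)c2c(C)cc(OC(=O)c3c(C)cc(O)cc3O)cc2OC)cc1O | target

**Count**
Total steps: 9. Longest linear sequence: 7 steps (steps 1, 2, 3, 4, 5, 8, 9); the ring C branch (steps 6, 7) joins at step 8.

**Steps most likely to fail**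

Step 8. The crowded aroylpalladium may be captured only slowly by the weakly nucleophilic phenoxide, so that hydrodeiodination, intramolecular C–H arylation onto the neighbouring O-benzyl ring, or base-induced acyl scrambling of the depside could take over. The fallback makes the aryl–carbonyl bond first by carboxylation and then closes the ester by classical acyl substitution. It sets out from iodide 10: iodine–lithium exchange (n-BuLi, THF, −78 °C) should give [2,4-bis(benzyloxy)-6-methylphenyl]lithium F1, which is quenched with CO2 and acidified to 2,4-bis(benzyloxy)-6-methylbenzoic acid F2. With TFAA in toluene F2 should form 2,4-bis(benzyloxy)-6-methylbenzoic trifluoroacetic anhydride F3, which acylates the ring B 4-OH of phenol 7, and the route is rejoined at 12.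

Step 4. Acyl transfer from the di-ortho-substituted mixed anhydride may be slow, letting O-trifluoroacetylation, Friedel–Crafts C-acylation of the electron-rich phenol or double acylation compete. The fallback replaces acyl substitution by acyl–palladium chemistry. It sets out from acid 4: ipso-iododecarboxylation (I2, K3PO4, MeCN, 100 °C) should give 5-(benzyloxy)-2-iodo-1-methoxy-3-methylbenzene F4. Carbonylative coupling of F4 with CO and the 4-OH of methyl orsellinate 1 under the conditions of step 8, through [4-(benzyloxy)-2-methoxy-6-methylbenzoyl]palladium(II) iodide F5, should come back to the route at 6.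

Step 3. Hydroxide attack at the shielded ester carbonyl may stall, leaving the saponification incomplete. The fallback reaches the acid by a reduction–oxidation detour instead of acyl substitution. It sets out from ester 3: LiAlH4 (THF, 0 °C) should give [4-(benzyloxy)-2-methoxy-6-methylphenyl]methanol F6, MnO2 (CH2Cl2, rt) should oxidise it to 4-(benzyloxy)-2-methoxy-6-methylbenzaldehyde F7, and Pinnick oxidation (NaClO2, NaH2PO4, 2-methyl-2-butene, t-BuOH–H2O) should return to the route at acid 4.

**Further compounds**
F1 | step 8 | [2,4-bis(benzyloxy)-6-methylphenyl]lithium | [Li]c1c(C)cc(OCc2ccccc2)cc1OCc1ccccc1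
F2 | step 8 | 2,4-bis(benzyloxy)-6-methylbenzoic acid | OC(=O)c1c(C)cc(OCc2ccccc2)cc1OCc1ccccc1
F3 | step 8 | 2,4-bis(benzyloxy)-6-methylbenzoic trifluoroacetic anhydride | O=C(OC(=O)C(F)(F)F)c1c(C)cc(OCc2ccccc2)cc1OCc1ccccc1
F4 | step 4 | 5-(benzyloxy)-2-iodo-1-methoxy-3-methylbenzene | COc1cc(OCc2ccccc2)cc(C)c1I
F5 | step 4 | [4-(benzyloxy)-2-methoxy-6-methylbenzoyl]palladium(II) iodide (Xantphos on Pd not drawn) | O=C([Pd]I)c1c(C)cc(OCc2ccccc2)cc1OC
F6 | step 3 | [4-(benzyloxy)-2-methoxy-6-methylphenyl]methanol | OCc1c(C)cc(OCc2ccccc2)cc1OC
F7 | step 3 | 4-(benzyloxy)-2-methoxy-6-methylbenzaldehyde | O=Cc1c(C)cc(OCc2ccccc2)cc1OC
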